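**Retrosynthetic overview**

1. Numbering used throughout: ring A (six-membered) = C1, C6, C7 (isopropyl), C8 (O-angeloyl), C9 (OH), C10 (=C14H2); ring B (five-membered) = C1, C2, C3 (OAc), C5 (=C4H–C15H3), C6.
2. Endgame: desilylation of C9–O ⇐ angeloylation of C8–OH ⇐ methylenation of a C10 ketone, the oxidation level the key step needs.
3. Key disconnection: C1–C6 and C8–C9 together, by a domino intramolecular Michael/aldol reaction (α,α′-annulation) that folds an acyclic keto-dienal: ring B closes first (C1 onto C6), then ring A (C9 onto C8).
4. Enabling feature: C10 is flanked by C1 and C9, so as a ketone it is a 1,3-bis-nucleophile; C6–C7–C8 as an enal is the matching 1,3-bis-electrophile; the C15 methyl of the (Z)-ethylidene, cis to C3, relays the C3 configuration by allylic 1,3-strain.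
5. The chain comes from a propargylic acetate (C3 by asymmetric transfer hydrogenation, ethylidene geometry by syn-hydrostannation) and a (Z)-β-iodoenal, joined by a copper-mediated Stille-type coupling.

Key step: step 11

**Route**

Step 1
Reactants: 1 prop-1-yn-1-ylmagnesium bromide; 2 pent-4-enoyl chloride
Product: 4 oct-7-en-2-yn-4-one, via prop-1-yn-1-ylzinc chloride 3 (not isolated)
Conditions: ZnCl2, THF, 0 °C; then 2, Pd(PPh3)4 (2 mol %), 23 °C
Reagents that add atoms: none
Why: Negishi-type palladium-catalysed acylation of the alkynylzinc chloride (from transmetalation of the Grignard reagent) should give the ynone without over-addition; no stereocentre is formed.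

Step 2
Reactants: 4 oct-7-en-2-yn-4-one
Product: 5 (4S)-oct-7-en-2-yn-4-ol
Conditions: RuCl[(S,S)-TsDPEN](p-cymene) (1 mol %), iPrOH, 23 °C
Reagents that add atoms: none
Why: Noyori asymmetric transfer hydrogenation of an alkynyl ketone; the alkynyl group takes the role of the aryl group of acetophenone in the transition state, so the (S,S)-catalyst should give the (S)-carbinol (the future C3) and leave the alkene untouched.

Step 3
Reactants: 5 (4S)-oct-7-en-2-yn-4-ol
Product: 6 (4S)-oct-7-en-2-yn-4-yl acetate
Conditions: Ac2O, pyridine, DMAP (cat.), CH2Cl2, 0 → 23 °C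
Reagents that add atoms: acetic anhydride CC(=O)OC(C)=O
Why: DMAP-catalysed acetylation installs the C3 acetate of the target early, so that no hemiketal can form with the later C10 ketone; the stereocentre is not touched.

Step 4
Reactants: 6 (4S)-oct-7-en-2-yn-4-yl acetate
Product: 7 (4S)-7,8-dihydroxyoct-2-yn-4-yl acetate (both C7 epimers)
Conditions: OsO4 (2 mol %), N-methylmorpholine N-oxide, acetone/H2O, 0 → 23 °C
Reagents that add atoms: N-methylmorpholine N-oxide C[N+]1([O-])CCOCC1; water O
Why: Upjohn dihydroxylation; the terminal alkene reacts far faster than the internal alkyne, and the new carbinol centre is left uncontrolled because step 6 oxidizes it.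

Step 5
Reactants: 7 (4S)-7,8-dihydroxyoct-2-yn-4-yl acetate
Product: 8 (4S)-8-[(tert-butyldimethylsilyl)oxy]-7-hydroxyoct-2-yn-4-yl acetate (both C7 epimers)
Conditions: TBSCl, imidazole, CH2Cl2, 0 °C
Reagents that add atoms: tert-butyldimethylsilyl chloride CC(C)(C)[Si](C)(C)Cl
Why: Silylation is selective for the primary hydroxyl on steric grounds; no stereocentre is formed.

Step 6
Reactants: 8 (4S)-8-[(tert-butyldimethylsilyl)oxy]-7-hydroxyoct-2-yn-4-yl acetate
Product: 9 (4S)-8-[(tert-butyldimethylsilyl)oxy]-7-oxooct-2-yn-4-yl acetate
Conditions: Dess–Martin periodinane, CH2Cl2, 0 → 23 °C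
Reagents that add atoms: none
Why: Dess–Martin oxidation of the secondary alcohol gives the α-silyloxy ketone (C10) under non-basic conditions and removes the uncontrolled stereocentre.

Step 7
Reactants: 9 (4S)-8-[(tert-butyldimethylsilyl)oxy]-7-oxooct-2-yn-4-yl acetate
Product: 10 (2E,4S)-8-[(tert-butyldimethylsilyl)oxy]-7-oxo-3-(tributylstannyl)oct-2-en-4-yl acetate
Conditions: Bu3SnH, Mo(CO)3(CNtBu)3 (5 mol %), hydroquinone (cat.), THF, 55 °C
Reagents that add atoms: tributyltin hydride CCCC[SnH](CCCC)CCCC
Why: Molybdenum-catalysed hydrostannation of a propargylic ester is a syn addition that places tin on the carbon next to the acetoxy-bearing carbon, so the methyl group ends cis to C3, which is the (Z)-ethylidene geometry of the target.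

Step 8
Reactants: 11 prop-2-yn-1-ol; 12 isopropylmagnesium chloride
Product: 14 (2Z)-2-(iodomethylidene)-3-methylbutan-1-ol, via magnesium chelate 13 (not isolated)
Conditions: iPrMgCl (2.5 equiv), CuI (10 mol %), THF, −20 → 23 °C; then I2, −78 → 0 °C
Reagents that add atoms: iodine II
Why: Copper-catalysed anti-carbomagnesiation of propargyl alcohol delivers isopropyl to the internal carbon while the alkoxide holds magnesium on the terminal carbon in a five-membered chelate; iodinolysis with retention fixes iodine cis to CH2OH.

Step 9
Reactants: 14 (2Z)-2-(iodomethylidene)-3-methylbutan-1-ol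
Product: 15 (2Z)-2-(iodomethylidene)-3-methylbutanal
Conditions: MnO2, CH2Cl2, 23 °C
Reagents that add atoms: none
Why: Allylic oxidation with MnO2 stops at the aldehyde and should retain the alkene geometry; the enal is used at once.

Step 10
Reactants: 10 (2E,4S)-8-[(tert-butyldimethylsilyl)oxy]-7-oxo-3-(tributylstannyl)oct-2-en-4-yl acetate; 15 (2Z)-2-(iodomethylidene)-3-methylbutanal
Product: 16 (2Z,5S)-5-acetoxy-9-[(tert-butyldimethylsilyl)oxy]-4-[(Z)-ethylidene]-8-oxo-2-(propan-2-yl)non-2-enal
Conditions: Cu(O2C-C4H3S) (copper thiophene-2-carboxylate, 1.5 equiv), NMP, 0 → 23 °C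
Reagents that add atoms: none
Why: Copper-mediated Stille-type coupling of an alkenylstannane with an alkenyl iodide proceeds with retention at both alkenes and, being palladium-free, does not ionize the allylic acetate; the geometry of the enal double bond is of no consequence because C6 becomes sp3 in step 11.

Step 11
Reactants: 16 (2Z,5S)-5-acetoxy-9-[(tert-butyldimethylsilyl)oxy]-4-[(Z)-ethylidene]-8-oxo-2-(propan-2-yl)non-2-enal
Product: 18 ketol (C10 ketone; C9 OTBS; C8 OH; trans-fused rings A/B), via ring B keto-aldehyde 17 (not isolated)
Conditions: pyrrolidine (30 mol %), PhCO2H (30 mol %), CHCl3 (0.01 M), 23 °C; then pH 5 aqueous buffer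
Reagents that add atoms: none
Why: Pyrrolidine turns the C10 ketone reversibly into its enamines and the enal into its iminium ion; the C1 enamine adds to C6 (intramolecular Michael addition, 5-exo-trig) to close ring B and give 17, whose C9 enamine then attacks the released C8 aldehyde (intramolecular enamine aldol, 6-enolendo-exo-trig) to close ring A, and hydrolysis returns the ketone. The closest known reaction type is the amine-mediated α,α′-annulation of a ketone with an α,β-unsaturated aldehyde (Stork enamine Michael addition followed by aldol closure), run here within one chain so that it folds into both rings. C6 should be set by the C3 acetate: allylic 1,3-strain with the C15 methyl keeps C3–H in the diene plane, the tether leaves from one face and the acetoxy group lies on the other, so C6–H ends cis to the acetoxy group; C1 is α to the ketone, equilibrates through the enamine and should settle trans to the C6 side chain (trans ring fusion). C7 is α to the aldehyde, epimerizes before ring A closes and should enter the chair-like aldol transition state with isopropyl equatorial; the C9 enamine carries OTBS anti to nitrogen (allylic strain with the pyrrolidine ring), so bond formation perpendicular to the enamine plane leaves OTBS axial, and the formyl C=O aligns antiperiplanar to the C9–O bond (dipole minimization, acid-bridged towards the iminium nitrogen), which should give the axial C8 carbinol trans to OTBS. The step needs site selectivity between the two enamines and between 1,4- and 1,6-addition, which ring size secures (C9 onto C6 would make a seven-membered ring, C1 onto C4 would be 5-endo); it must also stop at the ketol, for which the buffered conditions at 23 °C are chosen to avoid dehydration.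

Step 12
Reactants: 18 ketol (1R,3S,6S,7S,8S,9R)
Product: 19 C10-methylene alcohol (1R,3S,6R,7S,8S,9S)
Conditions: Zn, CH2Br2, TiCl4, THF, 0 → 23 °C
Reagents that add atoms: dibromomethane BrCBr
Why: Takai–Lombardo methylenation is non-basic, so it should convert the hindered, enolizable β-hydroxy ketone into the exocyclic alkene without retro-aldol cleavage or epimerization at C1 and C9, and it leaves the acetate alone.

Step 13
Reactants: 19 C10-methylene alcohol; 20 angelic acid
Product: 22 C8 angelate C9 silyl ether (1R,3S,6R,7S,8S,9S), via mixed anhydride 21 (not isolated)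
Conditions: 2,4,6-Cl3C6H2COCl, Et3N, toluene, 23 °C; then 19, toluene, 80 °C
Reagents that add atoms: none
Why: Yamaguchi-type mixed-anhydride esterification run without a nucleophilic catalyst should acylate the hindered axial C8 hydroxyl while avoiding the addition–elimination pathway that isomerizes angelates to tiglates; the stereocentres are not touched.

Step 14
Reactants: 22 C8 angelate C9 silyl ether
Product: 23 target CNP0113604.1
Conditions: HF·pyridine, pyridine/THF, 0 → 23 °C
Reagents that add atoms: none
Why: Buffered fluoride desilylation frees the C9 hydroxyl without touching the two esters or the exocyclic alkenes, and the trans-diaxial arrangement of C8–O and C9–O should prevent acyl migration.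

**Compound list**

1 | prop-1-yn-1-ylmagnesium bromide | CC#C[Mg]Br | starting material
2 | pent-4-enoyl chloride | C=CCCC(=O)Cl | starting material
3 | prop-1-yn-1-ylzinc chloride | CC#C[Zn]Cl | intermediate (not isolated)
4 | oct-7-en-2-yn-4-one | CC#CC(=O)CCC=C | intermediate
5 | (4S)-oct-7-en-2-yn-4-ol | CC#C[C@@H](O)CCC=C | intermediate
6 | (4S)-oct-7-en-2-yn-4-yl acetate | CC#C[C@@H](OC(C)=O)CCC=C | intermediate
7 | (4S)-7,8-dihydroxyoct-2-yn-4-yl acetate, both C7 epimers | CC#C[C@@H](OC(C)=O)CCC(O)CO | intermediate
8 | (4S)-8-[(tert-butyldimethylsilyl)oxy]-7-hydroxyoct-2-yn-4-yl acetate, both C7 epimers | CC#C[C@@H](OC(C)=O)CCC(O)CO[Si](C)(C)C(C)(C)C | intermediate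
9 | (4S)-8-[(tert-butyldimethylsilyl)oxy]-7-oxooct-2-yn-4-yl acetate | CC#C[C@@H](OC(C)=O)CCC(=O)CO[Si](C)(C)C(C)(C)C | intermediate
10 | (2E,4S)-8-[(tert-butyldimethylsilyl)oxy]-7-oxo-3-(tributylstannyl)oct-2-en-4-yl acetate | C/C=C(\[C@@H](OC(C)=O)CCC(=O)CO[Si](C)(C)C(C)(C)C)[Sn](CCCC)(CCCC)CCCC | intermediate
11 | prop-2-yn-1-ol | C#CCO | starting material
12 | isopropylmagnesium chloride | CC(C)[Mg]Cl | starting material
13 | magnesium chelate, 4-isopropyl-2,5-dihydro-1,2-oxamagnesole | CC(C)C1=C[Mg]OC1 | intermediate (not isolated)
14 | (2Z)-2-(iodomethylidene)-3-methylbutan-1-ol | OC/C(C(C)C)=C\I | intermediate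
15 | (2Z)-2-(iodomethylidene)-3-methylbutanal | O=C/C(C(C)C)=C\I | intermediate
16 | (2Z,5S)-5-acetoxy-9-[(tert-butyldimethylsilyl)oxy]-4-[(Z)-ethylidene]-8-oxo-2-(propan-2-yl)non-2-enal | CC(C)(C)[Si](C)(C)OCC(=O)CC[C@H](OC(C)=O)/C(=C\C)/C=C(\C=O)C(C)C | intermediate
17 | ring B keto-aldehyde: cyclopentane with C1 2-[(tert-butyldimethylsilyl)oxy]acetyl, C3 acetoxy, C5 (Z)-ethylidene and C6 CH(iPr)CHO; C1/C6 trans, C3–OAc cis to C6–H; 1R,3S,6S, C7 epimers | O=C(CO[Si](C)(C)C(C)(C)C)[C@@H]1C[C@H](OC(C)=O)/C(=C\C)[C@H]1C(C=O)C(C)C | intermediate (not isolated)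
18 | ketol: trans-fused bicycle with C10 ketone, C9 OTBS (axial), C8 OH (axial), C7 isopropyl (equatorial), C3 OAc, C5 (Z)-ethylidene; 1R,3S,6S,7S,8S,9R | O=C1[C@H](O[Si](C)(C)C(C)(C)C)[C@@H](O)[C@@H](C(C)C)[C@@H]2/C(=C/C)[C@@H](OC(C)=O)C[C@@H]12 | intermediate
19 | C10-methylene alcohol: as 18 with C10=C14H2; 1R,3S,6R,7S,8S,9S | C=C1[C@H](O[Si](C)(C)C(C)(C)C)[C@@H](O)[C@@H](C(C)C)[C@@H]2/C(=C/C)[C@@H](OC(C)=O)C[C@@H]12 | intermediate
20 | angelic acid, (Z)-2-methylbut-2-enoic acid | C/C=C(/C)C(=O)O | starting material
21 | mixed anhydride of angelic acid and 2,4,6-trichlorobenzoic acid | C/C=C(/C)C(=O)OC(=O)c1c(Cl)cc(Cl)cc1Cl | intermediate (not isolated)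
22 | C8 angelate C9 silyl ether: as 19 with C8 O-angeloyl; 1R,3S,6R,7S,8S,9S | C=C1[C@H](O[Si](C)(C)C(C)(C)C)[C@@H](OC(=O)/C(C)=C\C)[C@@H](C(C)C)[C@@H]2/C(=C/C)[C@@H](OC(C)=O)C[C@@H]12 | intermediate
23 | CNP0113604.1: 3-acetoxy-8-angeloyloxy-9-hydroxy bicycle with C5 (Z)-ethylidene and C10 exocyclic methylene; 1R,3S,6R,7S,8S,9S | C=C1[C@H](O)[C@@H](OC(=O)/C(C)=C\C)[C@@H](C(C)C)[C@@H]2/C(=C/C)[C@@H](OC(C)=O)C[C@@H]12 | target

**Step count and risks**

Total step count: 14. Longest linear sequence: 12 (steps 1–7 and 10–14); steps 8 and 9 form the two-step side branch.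

The three steps most likely to fail:

Step 11. The cascade may stall after the first ring closure, the ketol may lose water to the conjugated enone, or reversible retro-aldol/aldol may erode facial control at C8 and C9. The fallback sets out from 16 and separates the two ring closures. The Michael reaction is run alone (pyrrolidine without acid, short contact time) and the ring B keto-aldehyde 17 is isolated. 17 is then treated with (c-C6H11)2BCl and Et3N in Et2O at −78 °C, which should enolize the ketone on the C9 side to the (E)-dicyclohexylboron enolate F1. F1 closes ring A onto the C8 aldehyde through a closed Zimmerman–Traxler transition state (OTBS axial from the E-enolate, the boron-bridged aldehyde oxygen axial). Buffered methanolic work-up releases the ketol, and the fallback comes back to the route at 18.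

Step 13. The hindered axial C8 hydroxyl may not be acylated, or the (Z)-acyl group may isomerize to the (E)-isomer during the long heating. The fallback sets out from 19 and builds the angelate on the molecule. 19 is esterified with 2-[bis(2,2,2-trifluoroethoxy)phosphoryl]propanoic acid and dicyclohexylcarbodiimide (acylation through the phosphonoketene, which is suited to hindered alcohols) to give the phosphonate ester F2. Still–Gennari olefination of F2 with acetaldehyde (KN(SiMe3)2, 18-crown-6, THF, −78 °C) should form the (Z)-2-methylbut-2-enoate directly, and the fallback comes back to the route at 22.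

Step 12. The β-hydroxy ketone may undergo retro-aldol cleavage, C1 or C9 may epimerize, or the hindered carbonyl may react incompletely with the titanium–zinc methylene reagent. The fallback sets out from 18 and uses a Peterson olefination in two stages. Addition of Me3SiCH2MgCl/CeCl3 in THF at −78 °C (a weakly basic organocerium reagent that should prefer the ketone to the acetate) gives the β-hydroxysilane F3. Acid-promoted anti-elimination (TsOH cat., CH2Cl2, 0 °C) then forms the exocyclic methylene, and the fallback comes back to the route at 19.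

**Further compounds**

F1 | step 11 | (E)-dicyclohexylboron enolate of 17 on the C9 side | C1CCCCC1B(C1CCCCC1)O/C(=C/O[Si](C)(C)C(C)(C)C)[C@@H]1C[C@H](OC(C)=O)/C(=C\C)[C@H]1C(C=O)C(C)C
F2 | step 13 | C8 2-[bis(2,2,2-trifluoroethoxy)phosphoryl]propanoate of 19 | C=C1[C@H](O[Si](C)(C)C(C)(C)C)[C@@H](OC(=O)C(C)P(=O)(OCC(F)(F)F)OCC(F)(F)F)[C@@H](C(C)C)[C@@H]2/C(=C/C)[C@@H](OC(C)=O)C[C@@H]12
F3 | step 12 | C10 tertiary alcohol bearing a (trimethylsilyl)methyl group, from addition to 18 | C[Si](C)(C)CC1(O)[C@H](O[Si](C)(C)C(C)(C)C)[C@@H](O)[C@@H](C(C)C)[C@@H]2/C(=C/C)[C@@H](OC(C)=O)C[C@@H]12
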